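All runs come from a simulation on assumed constants; scatter was added.

A small charge shows the loss plainly: in Thursday's flask, with 10 mM of substrate, target reads 76.3 % at 25.0 h but 61.5 % at 40.0 h, while side product keeps climbing.

| flask | substrate | coupling partner | free catalyst | remark | time |
|---|---|---|---|---|---|
| Wednesday's | 20 mM | 22 mM | 0.40 mM | run made earlier |  |
| Thursday's | 10 mM | 22 mM | 0.40 mM | run made earlier |  |
| Tuesday's | 40 mM | 22 mM | 0.40 mM | run made earlier |  |
| dawn | 20 mM (fed, over 40.0 h) | 22.0 mM | 0.40 mM | all but substrate at the start; substrate goes in evenly over 40.0 h, the run ends at 40 h | 40 h |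
| dusk | 20 mM | 22.0 mM | 0.40 mM | everything together in a closed stirred flask, run for 40 h | 40 h |
| autumn | 20 mM | 22.0 mM | 0.40 mM | one stirred flow tank at steady state, fed with the mixture as stated, mean residence time 40 h |  |
| spring | 20 mM | 22.0 mM (fed, over 40.0 h) | 0.40 mM | a stirred flask in which coupling partner is dosed at a steady rate over 40.0 h without added volume, worked up at 40 h | 40 h |

| run | time / h | target / % | side product / % |
|---|---|---|---|
| Wednesday's | 3.00 | 12.0 | 0.1 |
| Wednesday's | 6.00 | 20.8 | 0.5 |
| Wednesday's | 12.0 | 35.6 | 3.5 |
| Wednesday's | 20.0 | 47.8 | 10.0 |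
| Wednesday's | 40.0 | 50.2 | 35.0 |
| Thursday's | 8.00 | 48.2 | 1.4 |
| Thursday's | 15.0 | 73.7 | 8.3 |
| Thursday's | 25.0 | 76.3 | 21.6 |
| Thursday's | 30.0 | 71.0 | 27.9 |
| Thursday's | 40.0 | 61.5 | 40.5 |
| Tuesday's | 8.00 | 15.1 | 0.7 |
| Tuesday's | 15.0 | 22.0 | 3.0 |
| Tuesday's | 25.0 | 25.9 | 8.6 |
| Tuesday's | 30.0 | 26.2 | 12.3 |
| Tuesday's | 40.0 | 25.0 | 19.0 |

(each reading ± 0.5 percentage points)

- the set-up with the highest share of target in all that became target or side product, at the outlet or at the end ("none" if the first two lie within 2 percentage points) (dawn / dusk / autumn / spring / none)
- share of target in all that became target or side product, at the outlet or at the end, dawn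
- share of target in all that became target or side product, at the outlet or at the end, dusk
- share of target in all that became target or side product, at the outlet or at the end, autumn
- share of target in all that became target or side product, at the outlet or at the end, spring

- the stated concentrations are those of everything mixed, before any reaction; amounts are the same in each set-up
- the numbers in the tables scatter by 0.5 percentage points (one standard deviation)
- the feed brings no volume worth counting
- the earlier runs were made in a closed, stirred flask

Over its last two readings, Wednesday's side product rises as if its rate were k[target][target], with k = 2.60 L mol⁻¹ h⁻¹. Tuesday's flask, with twice the substrate, reads 2.56 L mol⁻¹ h⁻¹, so we leave substrate out of this rate. Tuesday's made total also gives a pseudo-first-order constant for the coupling partner, 0.0402 h⁻¹.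

Call r the rate of making, T the total made by the end and t the time. Dosing against that constant gives, for spring,

T = 11.1 mM

The loss number is D = kTt, here for spring 1.15. Integrating d[target]/dt = r − k[target][target] gives two extreme flasks:

making steady: share of target = tanh(√D)/√D

making rising straight from nothing: share ≈ 1/(1 + D/5)

In spring, [coupling partner] starts from nothing and, with 24.9 h as its time of consumption against 40.0 h of dosing, rises while bending over; making follows it, so spring lies between the two, in a band from 73.7 % to 81.3 %. Dusk repeats Wednesday, whose reading is 58.9 %, lower than the band. We commit to spring over dusk.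

The forecast, resting on a loss that “fits second order in target”, named spring, with 68 % for dawn, 58.9 % for dusk, 57 % for autumn and 79 % for spring.

The flask gives spring: 70.1 % for dawn, 58.6 % for dusk, 57.7 % for autumn and 80.7 % for spring, inside our band .

    substrate + free catalyst → catalyst intermediate A (k = 1100 L mol⁻¹ h⁻¹)
    coupling partner + catalyst intermediate A ⇌ catalyst intermediate B (K = 6.00 L mol⁻¹, k = 130 L mol⁻¹ h⁻¹)
    catalyst intermediate B → by-product + catalyst intermediate C (k = 110 h⁻¹)
    catalyst intermediate C → free catalyst + target (k = 190 h⁻¹)
    target + by-product → side product (k = 2.40 L mol⁻¹ h⁻¹)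

Spring's simulated total, 11.0 mM, gives D = 1.15. Spring with 1.0 mM of free catalyst has D = 1.72, a band from 65.9 % to 74.4 %, and reads 71.5 %. At 40.0 h in spring, catalyst intermediate B passes on at 0.418 mM h⁻¹, faster than target and by-product meet at 0.190 mM h⁻¹. At 40.0 h in dusk the order is reversed, with making at 0.177 mM h⁻¹ against loss at 0.242 mM h⁻¹.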